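The constants used here are those of an exercise; no experiment stands behind them.

4 questions are enough for this flask; the last is the awkward one.

solid substrate 0.30 M; time 30 min
- how much target there is at 30 min, in percent of the solid substrate charged
- the change that raises the amount of target at 30 min, in percent of the solid substrate charged most ("none" if none brings more than 2 percentage points) (dawn / spring / none)
- amount of target at 30 min, in percent of the solid substrate charged, after spring
- given per volume of solution although it is solid: solid substrate
- at the start none of the solid substrate is in solution
- run time (flask): 30 min

    starting material ⇌ other conformer (K1 = 2.6, k1 = 0.089 min⁻¹)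
    starting material → target (k2 = 0.47 min⁻¹)
    other conformer → isomer of the product (k3 = 0.21 min⁻¹)
    target ⇌ isomer of the product (K4 = 2.9, k4 = 0.097 min⁻¹)
    solid substrate ⇌ starting material, rate k5*(cs5 - [starting material]) while solid is left; crystals form when [starting material] > cs5 (cs5 = 0.29 M, k5 = 0.19 min⁻¹)

*How long does the solid feed the solution?* I take the rate into an empty solution, the coefficient 0.19 min⁻¹ times the solubility 0.29 M, which is 0.0551 M min⁻¹. The charge of 0.30 M then lasts t_f = 5.44 min.

*When does the average molecule reach the target and isomer peaks?* Dissolved starting material lives τ = 1.79 min against its two forward steps. The mean arrival is therefore t_a = 0.5·t_f + τ = 4.51 min.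

*What happens to the pair then?* Starting material first gives target with the share f_k = 84.1 %, the kinetic share, while equilibrium holds f_e = 25.6 %, the thermodynamic one. The gap between them falls by a factor 2 every relaxation half-life, 5.31 min, and that is short against 30 min. So I count n, the number of relaxation half-lives between mean arrival and reading: n = 4.80. Then y = f_e + (f_k − f_e)·0.5^n = 27.7 %.

*Won't faster dissolution help?* Either change halves t_f, so t_a becomes 3.15 min and n rises to 5.05. The gap shrinks further and y becomes 27.4 %, a change of −0.30 percentage points. My choice is none.

The forecast gives 28.1 %, none and 27.5 %, saying “Doubling the dissolution coefficient behaves similarly”. My y is lower than its figure.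

The flask gives 28.1 %. The best change is none: dawn moves y by −0.48 points and spring by −0.54 points, leaving 27.5 %. At 300 min target stands at 25.6 %, close to f_e. With n = 4.80, the gap left at 30 min is 2.1 points by my count, and the flask shows 2.5 points.

Read the same flask at 8.0 min: n = 0.657, so target should hold 62.7 % of the pair. The flask gives 54.9 % target and 25.4 % isomer of the product, a share of 68.4 %.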